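**Strategy.** Bisoflavolin J is disconnected first across unit 2 (deoxybenzoin route on a symmetric 2-aryloxyresorcinol) and then, decisively, at the C3–C4 bond of ring C of unit 1, the 8-chloro-7-hydroxyisoflavone. Both carbons are carbonyl-derived: C4 comes from a salicylaldehyde CHO, C3 from an aryl ketone held on O1 through C2. A carbene-catalysed crossed benzoin reaction reverses the polarity of the aldehyde and, in one operation, forms C3–C4 and closes the pyranone ring as a 3-hydroxychroman-4-one that needs only dehydration. Its precursor is a 2-(phenacyloxy)benzaldehyde: 3-chloro-4-methoxysalicylaldehyde O-alkylated with the bromomethyl ketone of 4-(2,6-dimethoxyphenoxy)acetophenone.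

Key step: step 6

Remarks on the chemistry:
- Structure check: the target SMILES reads as an 8-chloro-7-hydroxyisoflavone (unit 1) whose ring B carries, at C4', an ether oxygen to C8 of a 7,4'-dihydroxyisoflavone (unit 2). There is no stereocentre, and the route below matches this atom for atom.
- Protecting groups: O7 of unit 1 and the two oxygens flanking the diaryl ether are all carried as methyl ethers. One BBr3 treatment then frees all three and releases only bromomethane. An acetal on O7 would release a formaldehyde-type electrophile next to the electron-rich resorcinol ring.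
- Bromoketone: it is made through its silyl enol ether, because the 2,6-dimethoxyphenoxy ring is itself open to electrophilic bromination.
- Assumption: the triazolium salt of step 6 and 4-hydroxyphenylacetonitrile (used in one fallback) are purchased.

**Route**

Step 1
Reactants: 1 2-chlororesorcinol
Product: 3 3-chloro-2,4-dihydroxybenzaldehyde, via aryl iminium chloride 2 (not isolated)
Conditions: POCl3, DMF, MeCN, −15 °C → rt; then H2O, 50 °C
Reagents that add atoms: N,N-dimethylformamide, CN(C)C=O; water, O
Why: Vilsmeier–Haack formylation of a resorcinol goes para to one hydroxyl and ortho to the other, and the two such positions of 1 are equivalent by symmetry, so one aldehyde should result after hydrolysis of the iminium salt.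

Step 2
Reactants: 3 3-chloro-2,4-dihydroxybenzaldehyde
Product: 4 3-chloro-2-hydroxy-4-methoxybenzaldehyde
Conditions: MeI (1.1 equiv), K2CO3 (1.0 equiv), acetone, rt
Reagents that add atoms: iodomethane, CI
Why: Williamson methylation should select the 4-hydroxyl, which is the more acidic (para to CHO, ortho to Cl) and free, whereas the 2-hydroxyl is held in a hydrogen bond to the aldehyde.

Step 3
Reactants: 5 2,6-dimethoxyphenol + 6 4'-fluoroacetophenone
Product: 7 1-[4-(2,6-dimethoxyphenoxy)phenyl]ethan-1-one
Conditions: K2CO3, DMSO, 130 °C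
Reagents that add atoms: none
Why: SNAr (addition–elimination) of the phenoxide on the para-acetyl-activated aryl fluoride, a standard way to 4-aryloxyacetophenones that tolerates ortho,ortho-disubstituted phenols.

Step 4
Reactants: 7 1-[4-(2,6-dimethoxyphenoxy)phenyl]ethan-1-one
Product: 9 2-bromo-1-[4-(2,6-dimethoxyphenoxy)phenyl]ethan-1-one, via trimethylsilyl enol ether 8 (not isolated)
Conditions: TMSOTf, iPr2NEt, CH2Cl2, 0 °C; then NBS, −20 → 0 °C
Reagents that add atoms: N-bromosuccinimide, O=C1CCC(=O)N1Br
Why: Soft enolisation to the silyl enol ether followed by electrophilic bromination with NBS should put bromine only alpha to the ketone, because the enol ether is far more nucleophilic than the dimethoxy-activated aryl ring.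

Step 5
Reactants: 4 3-chloro-2-hydroxy-4-methoxybenzaldehyde + 9 2-bromo-1-[4-(2,6-dimethoxyphenoxy)phenyl]ethan-1-one
Product: 10 3-chloro-2-{2-[4-(2,6-dimethoxyphenoxy)phenyl]-2-oxoethoxy}-4-methoxybenzaldehyde
Conditions: K2CO3 (1.2 equiv), acetone (or DMF), rt, work-up as soon as 4 is consumed
Reagents that add atoms: none
Why: Williamson O-alkylation of the remaining phenol by an SN2-activated phenacyl bromide, with mild base at room temperature so that aldol closure of the product to a 2-aroylbenzofuran (Rap–Stoermer) stays slow.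

Step 6
Reactants: 10 3-chloro-2-{2-[4-(2,6-dimethoxyphenoxy)phenyl]-2-oxoethoxy}-4-methoxybenzaldehyde
Product: 11 racemic 8-chloro-3-[4-(2,6-dimethoxyphenoxy)phenyl]-3-hydroxy-7-methoxy-2,3-dihydro-4H-chromen-4-one
Conditions: 2-(pentafluorophenyl)-6,7-dihydro-5H-pyrrolo[2,1-c][1,2,4]triazol-2-ium tetrafluoroborate (15 mol %), Et3N (20 mol %), toluene (0.05 M), rt, Ar
Reagents that add atoms: none
Why: The carbene freed from the triazolium salt by Et3N adds to the aldehyde carbon (future C4), proton transfer gives the Breslow enaminol, its nucleophilic carbon attacks the tethered aryl ketone carbonyl (future C3), and collapse of the adduct releases the carbene and the tertiary alpha-hydroxy ketone. This is an intramolecular crossed aldehyde–ketone benzoin reaction, a known entry to 3-hydroxychroman-4-ones from 2-(2-aryl-2-oxoethoxy)benzaldehydes. Ring C closes by a 6-exo-trig addition, the ketone C=O lying outside the forming six-membered ring. C3 is the only new stereocentre; the achiral catalyst gives the racemate, which is of no consequence because C3 becomes sp2 in step 7. The step needs aldehyde umpolung with cross- rather than homo-coupling, and acyl-anion addition rather than aldol closure of the ketone methylene onto the aldehyde. Only the aldehyde can form a Breslow intermediate, the tether allows only the six-membered closure onto a ketone activated by its alpha-aryloxy group, and a catalytic amount of weak amine base in a non-polar solvent keeps enolate formation negligible.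

Step 7
Reactants: 11 racemic 8-chloro-3-[4-(2,6-dimethoxyphenoxy)phenyl]-3-hydroxy-7-methoxy-2,3-dihydro-4H-chromen-4-one
Product: 13 8-chloro-3-[4-(2,6-dimethoxyphenoxy)phenyl]-7-methoxy-4H-chromen-4-one, via tertiary mesylate 12 (not isolated)
Conditions: MsCl, Et3N, CH2Cl2, 0 °C → rt
Reagents that add atoms: none
Why: Mesylation of the tertiary benzylic carbinol and base-induced 1,2-elimination across C2–C3 (alcohol dehydration via the sulfonate) should be driven by formation of the conjugated chromone, and it erases the C3 stereocentre.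

Step 8
Reactants: 13 8-chloro-3-[4-(2,6-dimethoxyphenoxy)phenyl]-7-methoxy-4H-chromen-4-one
Product: 14 8-chloro-3-[4-(2,6-dihydroxyphenoxy)phenyl]-7-hydroxy-4H-chromen-4-one
Conditions: BBr3 (8 equiv), CH2Cl2, −78 °C → rt; MeOH then H2O quench
Reagents that add atoms: none
Why: BBr3 cleavage of aryl methyl ethers should remove all three methyl groups in one operation, while the diaryl ether, the aryl chloride and the chromone are inert to it.

Step 9
Reactants: 14 8-chloro-3-[4-(2,6-dihydroxyphenoxy)phenyl]-7-hydroxy-4H-chromen-4-one + 15 4-hydroxyphenylacetic acid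
Product: 17 bisoflavolin J, 8-chloro-7-hydroxy-3-(4-{[7-hydroxy-3-(4-hydroxyphenyl)-4-oxo-4H-chromen-8-yl]oxy}phenyl)-4H-chromen-4-one, via deoxybenzoin 16 (not isolated)
Conditions: BF3·OEt2 (reaction medium), 85 °C; then DMF, MsCl, 50 → 80 °C; aqueous NaOAc work-up
Reagents that add atoms: N,N-dimethylformamide, CN(C)C=O
Why: BF3-promoted Friedel–Crafts acylation of the resorcinol ring of 14 can occur only at its two symmetry-equivalent positions (ortho to one hydroxyl, para to the other) to give the 2-hydroxydeoxybenzoin, whose methylene is then formylated by the DMF/MsCl iminium reagent and closes onto the ortho hydroxyl with loss of dimethylamine (deoxybenzoin route to isoflavones), while the chromone-deactivated ring A of unit 1 should stay untouched.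

**Compound list**

1 | 2-chlororesorcinol | Oc1cccc(O)c1Cl | starting material
2 | [(3-chloro-2,4-dihydroxyphenyl)methylidene]dimethylazanium chloride (not isolated) | C[N+](C)=Cc1ccc(O)c(Cl)c1O.[Cl-] | intermediate
3 | 3-chloro-2,4-dihydroxybenzaldehyde | O=Cc1ccc(O)c(Cl)c1O | intermediate
4 | 3-chloro-2-hydroxy-4-methoxybenzaldehyde | COc1ccc(C=O)c(O)c1Cl | intermediate
5 | 2,6-dimethoxyphenol | COc1cccc(OC)c1O | starting material
6 | 4'-fluoroacetophenone | CC(=O)c1ccc(F)cc1 | starting material
7 | 1-[4-(2,6-dimethoxyphenoxy)phenyl]ethan-1-one | CC(=O)c1ccc(Oc2c(OC)cccc2OC)cc1 | intermediate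
8 | ({1-[4-(2,6-dimethoxyphenoxy)phenyl]ethenyl}oxy)trimethylsilane (not isolated) | C=C(O[Si](C)(C)C)c1ccc(Oc2c(OC)cccc2OC)cc1 | intermediate
9 | 2-bromo-1-[4-(2,6-dimethoxyphenoxy)phenyl]ethan-1-one | O=C(CBr)c1ccc(Oc2c(OC)cccc2OC)cc1 | intermediate
10 | 3-chloro-2-{2-[4-(2,6-dimethoxyphenoxy)phenyl]-2-oxoethoxy}-4-methoxybenzaldehyde | COc1ccc(C=O)c(OCC(=O)c2ccc(Oc3c(OC)cccc3OC)cc2)c1Cl | intermediate
11 | racemic 8-chloro-3-[4-(2,6-dimethoxyphenoxy)phenyl]-3-hydroxy-7-methoxy-2,3-dihydro-4H-chromen-4-one | COc1ccc2c(c1Cl)OCC(O)(c1ccc(Oc3c(OC)cccc3OC)cc1)C2=O | intermediate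
12 | racemic 8-chloro-3-[4-(2,6-dimethoxyphenoxy)phenyl]-7-methoxy-4-oxo-3,4-dihydro-2H-chromen-3-yl methanesulfonate (not isolated) | COc1ccc2c(c1Cl)OCC(OS(C)(=O)=O)(c1ccc(Oc3c(OC)cccc3OC)cc1)C2=O | intermediate
13 | 8-chloro-3-[4-(2,6-dimethoxyphenoxy)phenyl]-7-methoxy-4H-chromen-4-one | COc1ccc2c(c1Cl)occ(-c1ccc(Oc3c(OC)cccc3OC)cc1)c2=O | intermediate
14 | 8-chloro-3-[4-(2,6-dihydroxyphenoxy)phenyl]-7-hydroxy-4H-chromen-4-one | O=c1c(-c2ccc(Oc3c(O)cccc3O)cc2)coc2c(Cl)c(O)ccc12 | intermediate
15 | 4-hydroxyphenylacetic acid | O=C(O)Cc1ccc(O)cc1 | starting material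
16 | 8-chloro-3-(4-{2,6-dihydroxy-3-[(4-hydroxyphenyl)acetyl]phenoxy}phenyl)-7-hydroxy-4H-chromen-4-one (not isolated) | O=C(Cc1ccc(O)cc1)c1ccc(O)c(Oc2ccc(-c3coc4c(Cl)c(O)ccc4c3=O)cc2)c1O | intermediate
17 | bisoflavolin J | O=c1c(-c2ccc(Oc3c(O)ccc4c(=O)c(-c5ccc(O)cc5)coc34)cc2)coc2c(Cl)c(O)ccc12 | target

**Step count.** Total: 9 steps. Longest linear sequence: 7 steps (steps 1, 2, 5, 6, 7, 8, 9 from 2-chlororesorcinol; equally steps 3, 4, 5, 6, 7, 8, 9 from 2,6-dimethoxyphenol).

**Steps most likely to fail**

1. Step 6. The base may enolise the ketone methylene and close it onto the aldehyde (aldol condensation towards a benzofuran). Alternatively, the donor-substituted aldehyde and ketone may react too slowly, so that intermolecular benzoin coupling or catalyst decay wins. Fallback: unit 1 would be built by the deoxybenzoin route, setting out from ketone 7 and starting material 1 and returning at 14.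
   - A Willgerodt–Kindler reaction of 7 (sulfur, morpholine, 130 °C) would give 2-[4-(2,6-dimethoxyphenoxy)phenyl]-1-(morpholin-4-yl)ethane-1-thione F1.
   - Hydrolysis (NaOH, aqueous EtOH, reflux; then acid) would give [4-(2,6-dimethoxyphenoxy)phenyl]acetic acid F2.
   - Acylation of 1 with F2 in BF3·OEt2 at 85 °C would give 1-(3-chloro-2,4-dihydroxyphenyl)-2-[4-(2,6-dimethoxyphenoxy)phenyl]ethan-1-one F3.
   - Closure with DMF/MsCl would give 8-chloro-3-[4-(2,6-dimethoxyphenoxy)phenyl]-7-hydroxy-4H-chromen-4-one F4.
   - BBr3 in CH2Cl2 would then give triol 14, where the route is rejoined.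

2. Step 9. The sparingly soluble triol may be acylated incompletely or at the wrong site (O-acylation, attack on ring B, self-condensation of the acid), and free phenols may be formylated or mesylated during closure. Fallback: a Houben–Hoesch reaction of 14 with 4-hydroxyphenylacetonitrile (ZnCl2, HCl gas, Et2O/dioxane, 0 °C) would give 1-{3-[4-(8-chloro-7-hydroxy-4-oxo-4H-chromen-3-yl)phenoxy]-2,4-dihydroxyphenyl}-2-(4-hydroxyphenyl)ethan-1-iminium chloride F5. Its hydrolysis in hot water would give deoxybenzoin 16, this time isolated and purified. Ring closure with triethyl orthoformate (pyridine, catalytic piperidine, reflux) would return to the route at 17.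

3. Step 7. Sulfonylation of the hindered tertiary carbinol may stall, or the sulfonate may ionise and rearrange (alpha-ketol-type shift) instead of eliminating. Fallback: 11 would be heated in 48% HBr/AcOH at reflux. Acid-promoted E1 loss of water through the aryl-stabilised C3 cation and cleavage of all three methyl ethers would then occur in one operation, giving triol 14 directly and bypassing 13.

**Further compounds**

F1 | step 6 | 2-[4-(2,6-dimethoxyphenoxy)phenyl]-1-(morpholin-4-yl)ethane-1-thione | COc1cccc(OC)c1Oc1ccc(CC(=S)N2CCOCC2)cc1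
F2 | step 6 | [4-(2,6-dimethoxyphenoxy)phenyl]acetic acid | COc1cccc(OC)c1Oc1ccc(CC(=O)O)cc1
F3 | step 6 | 1-(3-chloro-2,4-dihydroxyphenyl)-2-[4-(2,6-dimethoxyphenoxy)phenyl]ethan-1-one | COc1cccc(OC)c1Oc1ccc(CC(=O)c2ccc(O)c(Cl)c2O)cc1
F4 | step 6 | 8-chloro-3-[4-(2,6-dimethoxyphenoxy)phenyl]-7-hydroxy-4H-chromen-4-one | COc1cccc(OC)c1Oc1ccc(-c2coc3c(Cl)c(O)ccc3c2=O)cc1
F5 | step 9 | 1-{3-[4-(8-chloro-7-hydroxy-4-oxo-4H-chromen-3-yl)phenoxy]-2,4-dihydroxyphenyl}-2-(4-hydroxyphenyl)ethan-1-iminium chloride | [NH2+]=C(Cc1ccc(O)cc1)c1ccc(O)c(Oc2ccc(-c3coc4c(Cl)c(O)ccc4c3=O)cc2)c1O.[Cl-]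
F0 | step 7 | none | none
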